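**Plan** (labdane numbering: ring A = C1–C5 and C10, ring B = C5–C10, side chain C11–C16, C17 on C8; β = the face of the C10 methyl group)
1. Retrosynthetic cuts, in order: the O-acetyl and O-silyl groups; C7–O and C8–C17 (ketone chemistry at C8); C9–C11 (sp2–sp3 coupling of the complete side chain); C1–C10, which closes ring A; C4–C5 (reverse prenylation).
2. Forward: ring B is bought as 3-ethoxy-2-methylcyclohex-2-enone; C4/C5 and C1 are attached in two steps; ring A is closed by attack of C10 on C1; ring B is then functionalised at C7–C9 and the side chain is coupled at C9.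
3. Enabling feature: C10 is the methyl-bearing α-carbon of a ring B 2-methylcyclohex-2-enone (C9=O, C10=C5) and C4 is quaternary. Only the ring dienolate C9–C10–C5–C6 can form, it is nucleophilic at C10, and C5 stays sp2 during the closure.
4. Stereochemistry: C10 from the chiral palladium catalyst in the ring closure; C5 by α-face hydrogenation of C5=C6; C9 by equilibration next to the C8 ketone; C8 by equatorial MeMgBr attack; C7 by axial hydride delivery; the E-alkene is bought.

Key step: step 3

Assumption: the (R,R)-ligand is written in step 3 on the working hypothesis that it delivers (S)-7; the sense of induction has to be found by experiment, and the (S,S)-ligand is used if it is the opposite.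

Step 1
Reactants: 1 3-ethoxy-2-methylcyclohex-2-en-1-one; 2 (3-methylbut-2-en-1-yl)magnesium chloride
Product: 4 2-methyl-3-(2-methylbut-3-en-2-yl)cyclohex-2-en-1-one, via tertiary magnesium alkoxide 3 (not isolated)
Conditions: THF, −78 °C; then 2 M HCl, 0 → 25 °C
Reagents that add atoms: water, O
Why: Stork–Danheiser sequence in which the allylic Grignard reagent should add to the vinylogous ester carbonyl through its γ-carbon (six-membered SE2' transition state, kinetic at −78 °C) and acid hydrolysis transposes the carbonyl to give the 3-substituted enone, which has no stereocenter.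

Step 2
Reactants: 4 2-methyl-3-(2-methylbut-3-en-2-yl)cyclohex-2-en-1-one; 5 allyl tert-butyl carbonate
Product: 6 tert-butyl (E)-4-methyl-4-(2-methyl-3-oxocyclohex-1-en-1-yl)pent-2-en-1-yl carbonate
Conditions: (1,3-dimesitylimidazolidin-2-ylidene)dichloro(2-isopropoxybenzylidene)ruthenium (second-generation Hoveyda–Grubbs catalyst, 3 mol %), 5 (4 equiv), CH2Cl2, 40 °C
Reagents that add atoms: none
Why: Olefin cross-metathesis of a vinyl group next to a quaternary carbon (which does not homodimerise) with an unhindered allylic carbonate should give the E-alkene under thermodynamic control, while the tetrasubstituted enone alkene is inert.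

Step 3
Reactants: 6 tert-butyl (E)-4-methyl-4-(2-methyl-3-oxocyclohex-1-en-1-yl)pent-2-en-1-yl carbonate
Product: 7 (S)-5,5,8a-trimethyl-3,5,8,8a-tetrahydronaphthalen-1(2H)-one
Conditions: Pd2(dba)3·CHCl3 (2.5 mol %), (1R,2R)-N,N'-bis[2-(diphenylphosphino)benzoyl]cyclohexane-1,2-diamine (7.5 mol %), degassed toluene (0.01 M), 25 → 45 °C
Reagents that add atoms: none
Why: Proposed new method: zerovalent palladium ionises the allylic tert-butyl carbonate to a cationic π-allyl complex, and the tert-butoxide released on loss of CO2 removes a C6 hydrogen of the 2-methylcyclohex-2-enone (C4 is quaternary, so there is no chain γ-hydrogen and no β-hydride for palladium) to give the ring B dienolate, whose methyl-bearing α-carbon C10 attacks the CH2 terminus C1 of the π-allyl unit anti to palladium. The closest known reactions are the palladium-catalysed asymmetric allylic alkylation of ketone enolates to α-quaternary ketones and the base-mediated intramolecular deconjugative α-alkylation of 3-(ω-haloalkyl)-2-alkylcyclohex-2-enones, and their combination in an intramolecular enantioselective form on an unstabilised dienolate is what is new. Ring A is closed as a six-membered ring by attack at the distal allyl terminus through a chair-like six-centre array C10–C5–C4–C3–C2–C1, in which the anti π-allyl isomer (reached by π–σ–π equilibration) places the cis C2=C3 alkene inside the ring, whereas attack at C3 would give a cyclobutane and is excluded. The only new stereocenter, the quaternary C10, should be controlled by the C2-symmetric diphosphine ligand, which differentiates the two enantiotopic faces of the allyl unit, while the short tether couples the allyl face to the dienolate face in the ring-forming transition state. The step needs α- over γ- and O-alkylation and cyclisation over oligomerisation, which are secured because metal dienolates alkylate kinetically at the α-carbon, the cross-conjugated C8 enolate cannot reach C1, O-allylation is reversible under palladium catalysis and high dilution disfavours intermolecular alkylation. Because C5 stays sp2 (C5=C6), the ring fusion is not decided here but in step 4.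

Step 4
Reactants: 7 (S)-5,5,8a-trimethyl-3,5,8,8a-tetrahydronaphthalen-1(2H)-one
Product: 8 (4aS,8aS)-5,5,8a-trimethyloctahydronaphthalen-1(2H)-one
Conditions: H2 (4 bar), 10 % Pd/C, EtOH, 25 °C
Reagents that add atoms: none
Why: Heterogeneous hydrogenation should saturate the ring A alkene and add hydrogen to C5=C6 from the α-face, opposite the axial C10 methyl and the axial C4 methyl, which sets 5α-H and the trans ring fusion as in hydrogenations of 4,4,10-trimethyl-Δ5-octalins.

Step 5
Reactants: 8 (4aS,8aS)-5,5,8a-trimethyloctahydronaphthalen-1(2H)-one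
Product: 9 (4aS,8aS)-2-hydroxy-5,5,8a-trimethyloctahydronaphthalen-1(2H)-one (mixture of C2 epimers)
Conditions: LiN(iPr)2, THF, −78 °C; then 2-(phenylsulfonyl)-3-phenyloxaziridine, −78 °C; aq. NH4Cl
Reagents that add atoms: 2-(phenylsulfonyl)-3-phenyloxaziridine, O=S(=O)(c1ccccc1)N1OC1c1ccccc1
Why: Enolate oxidation with an N-sulfonyloxaziridine can occur only at C8 because C10 is quaternary, and the configuration of the new carbinol center is irrelevant since it is erased in step 7.

Step 6
Reactants: 9 (4aS,8aS)-2-hydroxy-5,5,8a-trimethyloctahydronaphthalen-1(2H)-one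
Product: 10 (4aS,8aS)-2-methoxy-5,5,8a-trimethyloctahydronaphthalen-1(2H)-one (mixture of C2 epimers)
Conditions: MeI, Ag2O, MeCN, 40 °C, dark
Reagents that add atoms: iodomethane, CI
Why: Purdie-type O-methylation under non-basic conditions should etherify the α-hydroxy ketone without α-ketol rearrangement and creates no new stereocenter.

Step 7
Reactants: 10 (4aS,8aS)-2-methoxy-5,5,8a-trimethyloctahydronaphthalen-1(2H)-one
Product: 11 (4aS,8aS)-2-methoxy-5,5,8a-trimethyl-3,4,4a,5,6,7,8,8a-octahydronaphthalen-1-yl trifluoromethanesulfonate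
Conditions: KN(SiMe3)2, THF, −78 °C; then PhNTf2, −78 → 0 °C; aq. NH4Cl
Reagents that add atoms: N-phenylbis(trifluoromethanesulfonimide), O=S(=O)(N(c1ccccc1)S(=O)(=O)C(F)(F)F)C(F)(F)F
Why: O-Triflation of the only possible enolate (C8=C9) gives the α-methoxy enol triflate and removes the C8 stereocenter.

Step 8
Reactants: 12 (E)-3-methylpent-2-en-4-yn-1-ol
Product: 13 tert-butyl{[(E)-3-methylpent-2-en-4-yn-1-yl]oxy}diphenylsilane
Conditions: tert-butyl(chloro)diphenylsilane, imidazole, CH2Cl2, 0 → 25 °C
Reagents that add atoms: tert-butyl(chloro)diphenylsilane, CC(C)(C)[Si](Cl)(c1ccccc1)c1ccccc1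
Why: Standard silylation of the primary allylic alcohol gives an ether that survives the basic, organometallic and mildly acidic steps that follow, and the bought E-alkene is untouched.

Step 9
Reactants: 13 tert-butyl{[(E)-3-methylpent-2-en-4-yn-1-yl]oxy}diphenylsilane
Product: 14 tert-butyl{[(E)-3-methylpenta-2,4-dien-1-yl]oxy}diphenylsilane
Conditions: H2 (1 bar), Pd/CaCO3 poisoned with Pb(OAc)2, quinoline, hexane/EtOAc, 25 °C, stopped after 1 equiv H2
Reagents that add atoms: none
Why: Semihydrogenation over poisoned palladium should reduce the terminal alkyne to the vinyl group and leave the trisubstituted E-alkene in place.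

Step 10
Reactants: 11 (4aS,8aS)-2-methoxy-5,5,8a-trimethyl-3,4,4a,5,6,7,8,8a-octahydronaphthalen-1-yl trifluoromethanesulfonate; 14 tert-butyl{[(E)-3-methylpenta-2,4-dien-1-yl]oxy}diphenylsilane
Product: 17 (13E)-15-(tert-butyldiphenylsilyloxy)-17-norlabd-13-en-8-one (5α-H, 9α-H, 10β-CH3), via B-alkyl-9-borabicyclononane 15 (not isolated), via methyl enol ether 16 (not isolated)
Conditions: 14, 9-BBN, THF, 0 → 25 °C; then 11, Pd(dppf)Cl2 (5 mol %), AsPh3 (10 mol %), Cs2CO3, DMF/THF/H2O, 60 °C; then 1 M HCl, THF, 25 °C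
Reagents that add atoms: water, O
Why: Anti-Markovnikov hydroboration of the vinyl group by 9-BBN and B-alkyl Suzuki–Miyaura coupling with the hindered enol triflate (compare couplings of 2,6,6-trimethylcyclohexenyl triflate) should give the enol ether, whose acid hydrolysis unveils the C8 ketone, with C9 protonated from the α-face and equilibrated next to the carbonyl to the equatorial 9β side chain.

Step 11
Reactants: 17 (13E)-15-(tert-butyldiphenylsilyloxy)-17-norlabd-13-en-8-one
Product: 18 (13E)-15-(tert-butyldiphenylsilyloxy)-7α-hydroxy-17-norlabd-13-en-8-one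
Conditions: LiN(iPr)2, THF, −78 °C; then 2-(phenylsulfonyl)-3-phenyloxaziridine, −78 °C; aq. NH4Cl
Reagents that add atoms: 2-(phenylsulfonyl)-3-phenyloxaziridine, O=S(=O)(c1ccccc1)N1OC1c1ccccc1
Why: Kinetic deprotonation at the C7 methylene (not at the hindered tertiary C9–H) and enolate oxidation with the oxaziridine by axial attack on the α-face should give mainly the 7α-alcohol, whose configuration is corrected in steps 13 and 14.

Step 12
Reactants: 18 (13E)-15-(tert-butyldiphenylsilyloxy)-7α-hydroxy-17-norlabd-13-en-8-one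
Product: 19 (13E)-15-(tert-butyldiphenylsilyloxy)-8α-methyl-17-norlabd-13-ene-7α,8β-diol
Conditions: MeMgBr (3 equiv), THF, −78 → 0 °C; aq. NH4Cl
Reagents that add atoms: methylmagnesium bromide, C[Mg]Br
Why: Grignard addition to the C8 ketone should occur by equatorial attack from the α-face, because the β-face is shielded by the syn-axial C10 methyl group, which sets the 8α-methyl and the axial 8β-hydroxyl group.

Step 13
Reactants: 19 (13E)-15-(tert-butyldiphenylsilyloxy)-8α-methyl-17-norlabd-13-ene-7α,8β-diol
Product: 20 (13E)-15-(tert-butyldiphenylsilyloxy)-8β-hydroxy-8α-methyl-17-norlabd-13-en-7-one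
Conditions: Dess–Martin periodinane, NaHCO3, CH2Cl2, 0 → 25 °C
Reagents that add atoms: none
Why: Periodinane oxidation converts the secondary C7 alcohol into the ketone, while the tertiary C8 alcohol cannot be oxidised and no stereocenter is touched.

Step 14
Reactants: 20 (13E)-15-(tert-butyldiphenylsilyloxy)-8β-hydroxy-8α-methyl-17-norlabd-13-en-7-one
Product: 21 (13E)-15-(tert-butyldiphenylsilyloxy)-8α-methyl-17-norlabd-13-ene-7β,8β-diol
Conditions: NaBH4, MeOH, 0 °C
Reagents that add atoms: none
Why: Borohydride reduction should deliver hydride axially on the α-face of C7 (the equatorial approach is hindered by the adjacent axial 8β-hydroxyl) and so give the equatorial 7β-alcohol, cis to the C8 hydroxyl.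

Step 15
Reactants: 21 (13E)-15-(tert-butyldiphenylsilyloxy)-8α-methyl-17-norlabd-13-ene-7β,8β-diol
Product: 22 (13E)-7β-acetoxy-15-(tert-butyldiphenylsilyloxy)-8α-methyl-17-norlabd-13-en-8β-ol
Conditions: Ac2O, pyridine, 4-(dimethylamino)pyridine (cat.), CH2Cl2, 0 → 25 °C
Reagents that add atoms: acetic anhydride, CC(=O)OC(C)=O
Why: Nucleophile-catalysed acylation acetylates the secondary equatorial C7 alcohol and leaves the tertiary axial C8 alcohol free.

Step 16
Reactants: 22 (13E)-7β-acetoxy-15-(tert-butyldiphenylsilyloxy)-8α-methyl-17-norlabd-13-en-8β-ol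
Product: 23 (13E)-7β-acetoxy-8α-methyl-17-norlabd-13-ene-8β,15-diol (target CNP0499846.1)
Conditions: HF·pyridine, pyridine, THF, 0 → 25 °C
Reagents that add atoms: none
Why: Buffered fluoride desilylation frees the primary allylic alcohol without acetate migration or cleavage and without touching any stereocenter.

**Compound list**
1 | 3-ethoxy-2-methylcyclohex-2-en-1-one | CCOC1=C(C)C(=O)CCC1 | starting material
2 | (3-methylbut-2-en-1-yl)magnesium chloride (0.5 M in THF) | CC(C)=CC[Mg]Cl | starting material
3 | chloromagnesium 3-ethoxy-2-methyl-1-(2-methylbut-3-en-2-yl)cyclohex-2-en-1-olate (racemic) | CCOC1=C(C)C(O[Mg]Cl)(CCC1)C(C)(C)C=C | intermediate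
4 | 2-methyl-3-(2-methylbut-3-en-2-yl)cyclohex-2-en-1-one | CC1=C(CCCC1=O)C(C)(C)C=C | intermediate
5 | allyl tert-butyl carbonate | C=CCOC(=O)OC(C)(C)C | starting material
6 | tert-butyl (E)-4-methyl-4-(2-methyl-3-oxocyclohex-1-en-1-yl)pent-2-en-1-yl carbonate | CC1=C(CCCC1=O)C(C)(C)/C=C/COC(=O)OC(C)(C)C | intermediate
7 | (S)-5,5,8a-trimethyl-3,5,8,8a-tetrahydronaphthalen-1(2H)-one | C1C=C2C(C)(C)C=CC[C@]2(C)C(=O)C1 | intermediate
8 | (4aS,8aS)-5,5,8a-trimethyloctahydronaphthalen-1(2H)-one | C1C[C@H]2C(C)(C)CCC[C@]2(C)C(=O)C1 | intermediate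
9 | (4aS,8aS)-2-hydroxy-5,5,8a-trimethyloctahydronaphthalen-1(2H)-one (C2 epimers) | C1C[C@H]2C(C)(C)CCC[C@]2(C)C(=O)C1O | intermediate
10 | (4aS,8aS)-2-methoxy-5,5,8a-trimethyloctahydronaphthalen-1(2H)-one (C2 epimers) | C1C[C@H]2C(C)(C)CCC[C@]2(C)C(=O)C1OC | intermediate
11 | (4aS,8aS)-2-methoxy-5,5,8a-trimethyl-3,4,4a,5,6,7,8,8a-octahydronaphthalen-1-yl trifluoromethanesulfonate | C1C[C@H]2C(C)(C)CCC[C@]2(C)C(OS(=O)(=O)C(F)(F)F)=C1OC | intermediate
12 | (E)-3-methylpent-2-en-4-yn-1-ol | OC/C=C(C)/C#C | starting material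
13 | tert-butyl{[(E)-3-methylpent-2-en-4-yn-1-yl]oxy}diphenylsilane | CC(C)(C)[Si](OC/C=C(C)/C#C)(c1ccccc1)c1ccccc1 | intermediate
14 | tert-butyl{[(E)-3-methylpenta-2,4-dien-1-yl]oxy}diphenylsilane | CC(C)(C)[Si](OC/C=C(C)/C=C)(c1ccccc1)c1ccccc1 | intermediate
15 | 9-[(E)-5-(tert-butyldiphenylsilyloxy)-3-methylpent-3-en-1-yl]-9-borabicyclo[3.3.1]nonane | CC(C)(C)[Si](OC/C=C(C)/CCB1C2CCCC1CCC2)(c1ccccc1)c1ccccc1 | intermediate
16 | tert-butyl{[(E)-5-[(4aS,8aS)-2-methoxy-5,5,8a-trimethyl-3,4,4a,5,6,7,8,8a-octahydronaphthalen-1-yl]-3-methylpent-2-en-1-yl]oxy}diphenylsilane | C1C[C@H]2C(C)(C)CCC[C@]2(C)C(CC/C(C)=C/CO[Si](c3ccccc3)(c3ccccc3)C(C)(C)C)=C1OC | intermediate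
17 | (13E)-15-(tert-butyldiphenylsilyloxy)-17-norlabd-13-en-8-one; (1R,4aS,8aS)-1-[(E)-5-(tert-butyldiphenylsilyloxy)-3-methylpent-3-en-1-yl]-5,5,8a-trimethyloctahydronaphthalen-2(1H)-one | C1C[C@H]2C(C)(C)CCC[C@]2(C)[C@@H](CC/C(C)=C/CO[Si](c3ccccc3)(c3ccccc3)C(C)(C)C)C1=O | intermediate
18 | (13E)-15-(tert-butyldiphenylsilyloxy)-7α-hydroxy-17-norlabd-13-en-8-one | O[C@@H]1C[C@H]2C(C)(C)CCC[C@]2(C)[C@@H](CC/C(C)=C/CO[Si](c3ccccc3)(c3ccccc3)C(C)(C)C)C1=O | intermediate
19 | (13E)-15-(tert-butyldiphenylsilyloxy)-8α-methyl-17-norlabd-13-ene-7α,8β-diol | O[C@@H]1C[C@H]2C(C)(C)CCC[C@]2(C)[C@@H](CC/C(C)=C/CO[Si](c3ccccc3)(c3ccccc3)C(C)(C)C)[C@@]1(C)O | intermediate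
20 | (13E)-15-(tert-butyldiphenylsilyloxy)-8β-hydroxy-8α-methyl-17-norlabd-13-en-7-one | O=C1C[C@H]2C(C)(C)CCC[C@]2(C)[C@@H](CC/C(C)=C/CO[Si](c3ccccc3)(c3ccccc3)C(C)(C)C)[C@@]1(C)O | intermediate
21 | (13E)-15-(tert-butyldiphenylsilyloxy)-8α-methyl-17-norlabd-13-ene-7β,8β-diol | O[C@H]1C[C@H]2C(C)(C)CCC[C@]2(C)[C@@H](CC/C(C)=C/CO[Si](c3ccccc3)(c3ccccc3)C(C)(C)C)[C@@]1(C)O | intermediate
22 | (13E)-7β-acetoxy-15-(tert-butyldiphenylsilyloxy)-8α-methyl-17-norlabd-13-en-8β-ol | CC(=O)O[C@H]1C[C@H]2C(C)(C)CCC[C@]2(C)[C@@H](CC/C(C)=C/CO[Si](c3ccccc3)(c3ccccc3)C(C)(C)C)[C@@]1(C)O | intermediate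
23 | (13E)-7β-acetoxy-8α-methyl-17-norlabd-13-ene-8β,15-diol (5α-H, 9α-H, 10β-CH3) | CC(=O)O[C@H]1C[C@H]2C(C)(C)CCC[C@]2(C)[C@@H](CC/C(C)=C/CO)[C@@]1(C)O | target

Total step count: 16. Longest linear sequence: 14 steps (steps 1–7 and 10–16; steps 8 and 9 prepare the side chain).

**Steps most likely to fail**

Step 3 (proposed new method). The hindered anti π-allyl isomer may be reached too slowly, so that oligomerisation wins over ring closure, or the ligand may not discriminate the faces well enough. The fallback sets out from 6 and comes back to the route at 8. Chemoselective hydrogenation of the disubstituted alkene of 6 (H2, RhCl(PPh3)3, benzene) should give tert-butyl 4-methyl-4-(2-methyl-3-oxocyclohex-1-en-1-yl)pentyl carbonate F1. CF3CO2H in CH2Cl2 removes the tert-butyl carbonate to give 3-(5-hydroxy-2-methylpentan-2-yl)-2-methylcyclohex-2-en-1-one F2. I2, PPh3 and imidazole convert it into 3-(5-iodo-2-methylpentan-2-yl)-2-methylcyclohex-2-en-1-one F3. KOtBu in t-BuOH/THF at high dilution then effects the classical intramolecular deconjugative α-alkylation of the same dienolate by the primary iodide, giving racemic 5,5,8a-trimethyl-3,5,6,7,8,8a-hexahydronaphthalen-1(2H)-one F4. Resolution by preparative HPLC on a chiral stationary phase gives (S)-5,5,8a-trimethyl-3,5,6,7,8,8a-hexahydronaphthalen-1(2H)-one F5, and hydrogenation under the conditions of step 4 gives 8.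

Step 10. Oxidative addition and transmetalation at the tetrasubstituted, electron-rich triflate next to the quaternary C10 may be too slow, so that protodeboronation and triflate hydrolysis take over. The fallback sets out from 9 (with borane 15, made from 14, as the side-chain source) and comes back at 17. Treatment of 15 with I2 and NaOMe should give tert-butyl{[(E)-5-iodo-3-methylpent-2-en-1-yl]oxy}diphenylsilane F6. Iodine–lithium exchange (t-BuLi, Et2O, −78 °C) and transmetalation to CeCl3 give an organocerium reagent that adds to the hindered ketone of 9 to give (4aS,8aS)-1-[(E)-5-(tert-butyldiphenylsilyloxy)-3-methylpent-3-en-1-yl]-5,5,8a-trimethyldecahydronaphthalene-1,2-diol F7. Catalytic TsOH in benzene then triggers a pinacol rearrangement: the tertiary C9 carbinol ionises, hydride shifts from C8, and the C8 ketone 17 results after equilibration of C9.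

Step 12. The axial C7 alkoxide may hinder the equatorial approach, giving poor facial selectivity, or the Grignard reagent may enolise the ketone instead of adding. The fallback sets out from 18 and comes back at 21, leaving out 19 and 20. Equilibration of 18 with DBU in CH2Cl2 should give the equatorial epimer (13E)-15-(tert-butyldiphenylsilyloxy)-7β-hydroxy-17-norlabd-13-en-8-one F8, in which the hydroxyl is coplanar with the carbonyl. Chelation-controlled addition of MeMgBr through the five-membered magnesium chelate, again from the α-face, then gives 21 directly.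

Further compounds
F1 | step 3 | tert-butyl 4-methyl-4-(2-methyl-3-oxocyclohex-1-en-1-yl)pentyl carbonate | CC1=C(CCCC1=O)C(C)(C)CCCOC(=O)OC(C)(C)C
F2 | step 3 | 3-(5-hydroxy-2-methylpentan-2-yl)-2-methylcyclohex-2-en-1-one | CC1=C(CCCC1=O)C(C)(C)CCCO
F3 | step 3 | 3-(5-iodo-2-methylpentan-2-yl)-2-methylcyclohex-2-en-1-one | CC1=C(CCCC1=O)C(C)(C)CCCI
F4 | step 3 | racemic 5,5,8a-trimethyl-3,5,6,7,8,8a-hexahydronaphthalen-1(2H)-one | C1C=C2C(C)(C)CCCC2(C)C(=O)C1
F5 | step 3 | (S)-5,5,8a-trimethyl-3,5,6,7,8,8a-hexahydronaphthalen-1(2H)-one | C1C=C2C(C)(C)CCC[C@]2(C)C(=O)C1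
F6 | step 10 | tert-butyl{[(E)-5-iodo-3-methylpent-2-en-1-yl]oxy}diphenylsilane | CC(C)(C)[Si](OC/C=C(C)/CCI)(c1ccccc1)c1ccccc1
F7 | step 10 | (4aS,8aS)-1-[(E)-5-(tert-butyldiphenylsilyloxy)-3-methylpent-3-en-1-yl]-5,5,8a-trimethyldecahydronaphthalene-1,2-diol (C1 and C2 epimers) | C1C[C@H]2C(C)(C)CCC[C@]2(C)C(O)(CC/C(C)=C/CO[Si](c3ccccc3)(c3ccccc3)C(C)(C)C)C1O
F8 | step 12 | (13E)-15-(tert-butyldiphenylsilyloxy)-7β-hydroxy-17-norlabd-13-en-8-one | O[C@H]1C[C@H]2C(C)(C)CCC[C@]2(C)[C@@H](CC/C(C)=C/CO[Si](c3ccccc3)(c3ccccc3)C(C)(C)C)C1=O
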